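**Plan**

- Numbering (tetralin): C1 = CH(CH3), C2/C3 = ring CH2, C4 = CH bearing the side chain, C4a/C8a = fusion carbons, C5 = ArH, C6 = C–CO2Me, C7/C8 = C–OH; side chain C11(CH3)–C12–C13–C14–C15(CH3)–C16H2OH.
- Enabling feature: in ring B both stereocentres sit on the benzylic carbons C1 and C4, and C2–C3, the bond between the two ring methylenes, touches neither a stereocentre nor ring A. C1 and C4 can therefore be made separately as allylic CH carbons on two ortho arms of ring A, and ring B shut at C2=C3.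
- Retrosynthetic cuts, in order: C6–CO2Me (ortho-lithiation); C2–C3 (ring-closing metathesis after adding back the alkene); C4–C11 (allylation of an aldehyde enamine, the aldehyde carbon becoming the C11 methyl); C4a–C4 (aryllithium + acrolein); C1–CH3 (SN2′ methylation); C13–C14 (alkyl–alkyl coupling).
- Forward: ring A is bought as 2,3-dimethoxybenzaldehyde; the C1 arm is built, the arene is brominated at C4a, the C4 arm with the whole side chain is attached in one coupling, ring B is closed last, then hydrogenation, C6 carboxylation and ether cleavage.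
- Stereochemistry: C15 from (R)-3-bromo-2-methylpropan-1-ol; C1 (R) from ligand-controlled copper SN2′ methylation; C4 (S) from the iridium ligand and C11 (S) from the amine catalyst of one dual-catalytic step; the metathesis creates no stereocentre.

Key step: step 12

Assumption: in the two ligand-controlled steps the sense of induction is assigned by analogy with the parent 1-arylallyl systems; the antipodes named, (S,Sp)-Taniaphos [(Sp)-1-{(S)-α-(dimethylamino)-2-(diphenylphosphino)benzyl}-2-(diphenylphosphino)ferrocene] for (R)-C1 and (R)-L [(R)-5-(dinaphtho[2,1-d:1′,2′-f][1,3,2]dioxaphosphepin-4-yl)-5H-dibenzo[b,f]azepine] for (S)-C4, are the ones taken to give these centres, and both mirror-image ligands are commercial should a first run show the opposite sense.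

**Route**

Step 1
Reactants: 1 2,3-dimethoxybenzaldehyde
Product: 2 1-(2,3-dimethoxyphenyl)prop-2-en-1-ol (racemic)
Conditions: CH2=CHMgBr, THF, 0 °C; H2O quench
Reagents that add atoms: vinylmagnesium bromide, C=C[Mg]Br
Why: 1,2-addition of a vinyl Grignard reagent to an aryl aldehyde is routine, and the racemic carbinol centre is of no consequence because step 2 removes it.

Step 2
Reactants: 2 1-(2,3-dimethoxyphenyl)prop-2-en-1-ol
Product: 3 (E)-1-(3-bromoprop-1-en-1-yl)-2,3-dimethoxybenzene
Conditions: PBr3 (0.4 equiv), Et2O, 0 °C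
Reagents that add atoms: phosphorus tribromide, BrP(Br)Br
Why: bromination of a 1-arylallyl alcohol with PBr3 proceeds with allylic transposition (SN2′ or ion-pair return at the primary terminus), because the conjugated (E)-cinnamyl bromide is the thermodynamic product; the labile bromide is used at once.

Step 3
Reactants: 3 (E)-1-(3-bromoprop-1-en-1-yl)-2,3-dimethoxybenzene
Product: 4 1-[(2R)-but-3-en-2-yl]-2,3-dimethoxybenzene
Conditions: MeMgBr (1.2 equiv, Et2O), CuBr·SMe2 (3 mol %), (S,Sp)-Taniaphos (3.6 mol %), CH2Cl2, −75 °C, slow addition of 3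
Reagents that add atoms: methylmagnesium bromide, C[Mg]Br
Why: copper-catalysed asymmetric allylic alkylation of a cinnamyl bromide with MeMgBr is an established SN2′ route to 3-arylbut-1-enes, in which the chiral bisphosphine–copper complex delivers methyl to one enantioface of the benzylic γ-carbon and so sets C1 as R under ligand control.

Step 4
Reactants: 4 1-[(2R)-but-3-en-2-yl]-2,3-dimethoxybenzene
Product: 5 1-bromo-2-[(2R)-but-3-en-2-yl]-3,4-dimethoxybenzene
Conditions: NBS (1.05 equiv), MeCN, 0 °C, dark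
Reagents that add atoms: N-bromosuccinimide, O=C1CCC(=O)N1Br
Why: electrophilic aromatic bromination should go para to the outer, conjugated methoxy group (the flanked inner one is twisted out of plane) as it does in 2,3-dimethoxytoluene, and in polar solvent without light the electron-rich ring should react ahead of the monosubstituted alkene and the benzylic C–H, so C1 is untouched.

Step 5
Reactants: 5 1-bromo-2-[(2R)-but-3-en-2-yl]-3,4-dimethoxybenzene
Product: 7 1-{2-[(2R)-but-3-en-2-yl]-3,4-dimethoxyphenyl}prop-2-en-1-ol (both carbinol epimers), via aryllithium 6 (not isolated)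
Conditions: n-BuLi, THF, −78 °C; then acrolein, −78 °C; H2O quench
Reagents that add atoms: acrolein, C=CC=O
Why: bromine–lithium exchange at −78 °C is much faster than deprotonation of the C1–H, and the aryllithium adds 1,2 to acrolein at low temperature to give the aryl vinyl carbinol, whose carbinol configuration is irrelevant because step 9 ionises that centre.

Step 6
Reactants: 8 (R)-3-bromo-2-methylpropan-1-ol
Product: 9 [(2R)-3-bromo-2-methylpropoxy]tri(propan-2-yl)silane
Conditions: TIPSCl, imidazole, DMF, 23 °C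
Reagents that add atoms: chlorotri(propan-2-yl)silane, CC(C)[Si](Cl)(C(C)C)C(C)C
Why: silylation of a primary alcohol with a silyl chloride and imidazole is standard and leaves the stereocentre (the future C15) untouched.

Step 7
Reactants: 9 [(2R)-3-bromo-2-methylpropoxy]tri(propan-2-yl)silane
Product: 10 {[(2S)-2-methyloct-7-en-1-yl]oxy}tri(propan-2-yl)silane
Conditions: pent-4-enylMgBr (THF solution, 1.5 equiv), Li2CuCl4 (3 mol %), NMP, THF, 0 → 23 °C
Reagents that add atoms: pent-4-enylmagnesium bromide, C=CCCC[Mg]Br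
Why: copper-catalysed alkyl–alkyl cross-coupling of a primary bromide with a primary Grignard reagent, routine for 3-oxy-2-methylpropyl halides, forms C13–C14 without touching the adjacent stereocentre (the descriptor changes from R to S only through CIP ranking).

Step 8
Reactants: 10 {[(2S)-2-methyloct-7-en-1-yl]oxy}tri(propan-2-yl)silane
Product: 12 (6S)-6-methyl-7-{[tri(propan-2-yl)silyl]oxy}heptanal, via ozonide 11 (not isolated)
Conditions: O3, CH2Cl2, −78 °C; then PPh3, −78 → 23 °C
Reagents that add atoms: ozone, [O-][O+]=O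
Why: ozonolysis with reductive work-up cleaves the only alkene to the aldehyde, and the silyl ether and the remote stereocentre are inert.

Step 9
Reactants: 7 1-{2-[(2R)-but-3-en-2-yl]-3,4-dimethoxyphenyl}prop-2-en-1-ol; 12 (6S)-6-methyl-7-{[tri(propan-2-yl)silyl]oxy}heptanal
Product: 14 (2S,6S)-2-[(1S)-1-{2-[(2R)-but-3-en-2-yl]-3,4-dimethoxyphenyl}prop-2-en-1-yl]-6-methyl-7-{[tri(propan-2-yl)silyl]oxy}heptan-1-ol, via aldehyde 13 (not isolated)
Conditions: [Ir(cod)Cl]2 (3 mol %), (R)-L (12 mol %), (R)-2-{bis[3,5-bis(trifluoromethyl)phenyl][(trimethylsilyl)oxy]methyl}pyrrolidine (15 mol %), (MeO)2P(O)OH (promoter), ClCH2CH2Cl, 25 °C; then MeOH, NaBH4, 0 °C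
Reagents that add atoms: none
Why: this is the known stereodivergent dual-catalytic α-allylation of linear aldehydes with racemic aryl vinyl carbinols (2,6-disubstituted aryl groups included), in which acid-promoted ionisation of either carbinol epimer gives a trivalent-iridium η3-allyl complex that the E-enamine of 12 attacks at the benzylic terminus; the iridium ligand alone fixes C4 (S), the (R)-amine, whose bulky diarylmethyl group shields one enamine face, alone fixes C11 (S), and the epimerisable α-branched aldehyde is reduced in the same flask.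

Step 10
Reactants: 14 (2S,6S)-2-[(1S)-1-{2-[(2R)-but-3-en-2-yl]-3,4-dimethoxyphenyl}prop-2-en-1-yl]-6-methyl-7-{[tri(propan-2-yl)silyl]oxy}heptan-1-ol
Product: 15 (2S,6S)-2-[(1S)-1-{2-[(2R)-but-3-en-2-yl]-3,4-dimethoxyphenyl}prop-2-en-1-yl]-6-methyl-7-{[tri(propan-2-yl)silyl]oxy}heptyl 4-methylbenzenesulfonate
Conditions: TsCl, Et3N, DMAP (cat), CH2Cl2, 0 → 23 °C
Reagents that add atoms: 4-methylbenzenesulfonyl chloride, Cc1ccc(cc1)S(Cl)(=O)=O
Why: sulfonylation of a primary alcohol is routine and turns the former aldehyde oxygen into a leaving group without affecting any stereocentre.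

Step 11
Reactants: 15 (2S,6S)-2-[(1S)-1-{2-[(2R)-but-3-en-2-yl]-3,4-dimethoxyphenyl}prop-2-en-1-yl]-6-methyl-7-{[tri(propan-2-yl)silyl]oxy}heptyl 4-methylbenzenesulfonate
Product: 16 2-[(2R)-but-3-en-2-yl]-1-[(3S,4S,8S)-4,8-dimethyl-9-{[tri(propan-2-yl)silyl]oxy}non-1-en-3-yl]-3,4-dimethoxybenzene
Conditions: LiEt3BH, THF, 0 → 23 °C
Reagents that add atoms: none
Why: LiEt3BH displaces primary sulfonates by hydride in an SN2 reduction, β-branched ones included, without touching isolated alkenes or the silyl ether, so the former aldehyde carbon becomes the C11 methyl group.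

Step 12
Reactants: 16 2-[(2R)-but-3-en-2-yl]-1-[(3S,4S,8S)-4,8-dimethyl-9-{[tri(propan-2-yl)silyl]oxy}non-1-en-3-yl]-3,4-dimethoxybenzene
Product: 17 (1R,4R)-7,8-dimethoxy-1-methyl-4-[(2S,6S)-6-methyl-7-{[tri(propan-2-yl)silyl]oxy}heptan-2-yl]-1,4-dihydronaphthalene
Conditions: second-generation Grubbs catalyst (H2IMes)(PCy3)Cl2Ru=CHPh (5 mol %), 1,4-benzoquinone (10 mol %), CH2Cl2 (0.005 M), 40 °C
Reagents that add atoms: none
Why: The ruthenium benzylidene exchanges with one terminal vinyl group to give an alkylidene, which adds across the other vinyl group through a ruthenacyclobutane and cycloreverts, releasing the C2=C3 alkene and, over the cycle, ethylene. The closest known reaction type is the ring-closing metathesis of 1,2-bis(allyl)arenes to 1,4-dihydronaphthalenes. Ring B is closed as a six-membered carbocycle by joining the terminal-alkene carbons C2 and C3 of two arms held ortho on ring A, a closure with only two sp3 atoms in the tether and therefore fast. No stereocentre is formed: C1, C4, C11 and C15 are spectators, so the trans-1,4 relationship is exactly the one installed in steps 3 and 9 (C4 is labelled R in 17 only because the ring alkene changes the CIP ranking). The step needs cyclisation over oligomerisation and no alkene migration; the first is secured by the ortho arrangement, the monosubstituted alkenes and dilution, the second by 1,4-benzoquinone, which intercepts ruthenium hydrides, by moderate temperature, and by taking 17 straight into step 13 before its doubly activated benzylic–allylic C–H bonds can isomerise or aromatise.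

Step 13
Reactants: 17 (1R,4R)-7,8-dimethoxy-1-methyl-4-[(2S,6S)-6-methyl-7-{[tri(propan-2-yl)silyl]oxy}heptan-2-yl]-1,4-dihydronaphthalene
Product: 18 (1R,4S)-7,8-dimethoxy-1-methyl-4-[(2S,6S)-6-methyl-7-{[tri(propan-2-yl)silyl]oxy}heptan-2-yl]-1,2,3,4-tetrahydronaphthalene
Conditions: H2 (1 atm), PtO2 (5 mol %), EtOAc, 23 °C
Reagents that add atoms: none
Why: heterogeneous hydrogenation of the cis-disubstituted ring alkene creates no stereocentre, and platinum is chosen over palladium because it causes far less double-bond migration into conjugation with ring A, which would scramble C1 or C4; arene and silyl ether are inert at 1 atm.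

Step 14
Reactants: 18 (1R,4S)-7,8-dimethoxy-1-methyl-4-[(2S,6S)-6-methyl-7-{[tri(propan-2-yl)silyl]oxy}heptan-2-yl]-1,2,3,4-tetrahydronaphthalene
Product: 20 methyl (5R,8S)-3,4-dimethoxy-5-methyl-8-[(2S,6S)-6-methyl-7-{[tri(propan-2-yl)silyl]oxy}heptan-2-yl]-5,6,7,8-tetrahydronaphthalene-2-carboxylate, via aryllithium 19 (not isolated)
Conditions: n-BuLi, TMEDA, Et2O, 0 → 23 °C; then cannulation into ClCO2Me (excess), THF, −78 °C
Reagents that add atoms: methyl chloroformate, COC(Cl)=O
Why: directed ortho-lithiation removes C6–H, the only ring hydrogen ortho to a methoxy group (the tertiary benzylic C–H bonds are kinetically much less acidic), and inverse addition of the aryllithium to excess chloroformate gives the methyl benzoate without over-addition.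

Step 15
Reactants: 20 methyl (5R,8S)-3,4-dimethoxy-5-methyl-8-[(2S,6S)-6-methyl-7-{[tri(propan-2-yl)silyl]oxy}heptan-2-yl]-5,6,7,8-tetrahydronaphthalene-2-carboxylate
Product: 21 methyl (5R,8S)-3,4-dihydroxy-8-[(2S,6S)-7-hydroxy-6-methylheptan-2-yl]-5-methyl-5,6,7,8-tetrahydronaphthalene-2-carboxylate (CNP0135649.1)
Conditions: BBr3 (4 equiv), CH2Cl2, −78 → 0 °C; then MeOH, 0 → 23 °C
Reagents that add atoms: none
Why: Lewis-acid ether cleavage with BBr3 removes both aryl methyl groups at or below 0 °C (the C7 ether helped by chelation to the ester carbonyl, the C8 ether through the cyclic catechol borate) while the methyl ester should persist, and the methanol quench returns any acyl bromide to the methyl ester and, through the HBr it releases, completes methanolysis of the primary silyl ether.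

**Compound list**

1 | 2,3-dimethoxybenzaldehyde | COc1cccc(C=O)c1OC | starting material
2 | 1-(2,3-dimethoxyphenyl)prop-2-en-1-ol (racemic) | COc1cccc(C(O)C=C)c1OC | intermediate
3 | (E)-1-(3-bromoprop-1-en-1-yl)-2,3-dimethoxybenzene | COc1cccc(/C=C/CBr)c1OC | intermediate
4 | 1-[(2R)-but-3-en-2-yl]-2,3-dimethoxybenzene | COc1cccc([C@H](C)C=C)c1OC | intermediate
5 | 1-bromo-2-[(2R)-but-3-en-2-yl]-3,4-dimethoxybenzene | COc1ccc(Br)c([C@H](C)C=C)c1OC | intermediate
6 | {2-[(2R)-but-3-en-2-yl]-3,4-dimethoxyphenyl}lithium | COc1ccc([Li])c([C@H](C)C=C)c1OC | intermediate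
7 | 1-{2-[(2R)-but-3-en-2-yl]-3,4-dimethoxyphenyl}prop-2-en-1-ol (both carbinol epimers) | COc1ccc(C(O)C=C)c([C@H](C)C=C)c1OC | intermediate
8 | (R)-3-bromo-2-methylpropan-1-ol | BrC[C@H](C)CO | starting material
9 | [(2R)-3-bromo-2-methylpropoxy]tri(propan-2-yl)silane | BrC[C@H](C)CO[Si](C(C)C)(C(C)C)C(C)C | intermediate
10 | {[(2S)-2-methyloct-7-en-1-yl]oxy}tri(propan-2-yl)silane | C=CCCCC[C@H](C)CO[Si](C(C)C)(C(C)C)C(C)C | intermediate
11 | 3-[(5S)-5-methyl-6-{[tri(propan-2-yl)silyl]oxy}hexyl]-1,2,4-trioxolane (ozonide, epimers at the ring carbon) | C1(CCCC[C@H](C)CO[Si](C(C)C)(C(C)C)C(C)C)OCOO1 | intermediate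
12 | (6S)-6-methyl-7-{[tri(propan-2-yl)silyl]oxy}heptanal | O=CCCCC[C@H](C)CO[Si](C(C)C)(C(C)C)C(C)C | intermediate
13 | (2S,6S)-2-[(1S)-1-{2-[(2R)-but-3-en-2-yl]-3,4-dimethoxyphenyl}prop-2-en-1-yl]-6-methyl-7-{[tri(propan-2-yl)silyl]oxy}heptanal | COc1ccc([C@@H](C=C)[C@@H](C=O)CCC[C@H](C)CO[Si](C(C)C)(C(C)C)C(C)C)c(c1OC)[C@H](C)C=C | intermediate
14 | (2S,6S)-2-[(1S)-1-{2-[(2R)-but-3-en-2-yl]-3,4-dimethoxyphenyl}prop-2-en-1-yl]-6-methyl-7-{[tri(propan-2-yl)silyl]oxy}heptan-1-ol | COc1ccc([C@@H](C=C)[C@@H](CO)CCC[C@H](C)CO[Si](C(C)C)(C(C)C)C(C)C)c(c1OC)[C@H](C)C=C | intermediate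
15 | (2S,6S)-2-[(1S)-1-{2-[(2R)-but-3-en-2-yl]-3,4-dimethoxyphenyl}prop-2-en-1-yl]-6-methyl-7-{[tri(propan-2-yl)silyl]oxy}heptyl 4-methylbenzenesulfonate | COc1ccc([C@@H](C=C)[C@@H](COS(=O)(=O)c2ccc(C)cc2)CCC[C@H](C)CO[Si](C(C)C)(C(C)C)C(C)C)c(c1OC)[C@H](C)C=C | intermediate
16 | 2-[(2R)-but-3-en-2-yl]-1-[(3S,4S,8S)-4,8-dimethyl-9-{[tri(propan-2-yl)silyl]oxy}non-1-en-3-yl]-3,4-dimethoxybenzene | COc1ccc([C@@H](C=C)[C@@H](C)CCC[C@H](C)CO[Si](C(C)C)(C(C)C)C(C)C)c(c1OC)[C@H](C)C=C | intermediate
17 | (1R,4R)-7,8-dimethoxy-1-methyl-4-[(2S,6S)-6-methyl-7-{[tri(propan-2-yl)silyl]oxy}heptan-2-yl]-1,4-dihydronaphthalene (trans) | COc1ccc2c(c1OC)[C@H](C)C=C[C@H]2[C@@H](C)CCC[C@H](C)CO[Si](C(C)C)(C(C)C)C(C)C | intermediate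
18 | (1R,4S)-7,8-dimethoxy-1-methyl-4-[(2S,6S)-6-methyl-7-{[tri(propan-2-yl)silyl]oxy}heptan-2-yl]-1,2,3,4-tetrahydronaphthalene | COc1ccc2c(c1OC)[C@H](C)CC[C@H]2[C@@H](C)CCC[C@H](C)CO[Si](C(C)C)(C(C)C)C(C)C | intermediate
19 | C6-lithio derivative of 18, [(5R,8S)-3,4-dimethoxy-5-methyl-8-[(2S,6S)-6-methyl-7-{[tri(propan-2-yl)silyl]oxy}heptan-2-yl]-5,6,7,8-tetrahydronaphthalen-2-yl]lithium | [Li]c1cc2c(c(OC)c1OC)[C@H](C)CC[C@H]2[C@@H](C)CCC[C@H](C)CO[Si](C(C)C)(C(C)C)C(C)C | intermediate
20 | methyl (5R,8S)-3,4-dimethoxy-5-methyl-8-[(2S,6S)-6-methyl-7-{[tri(propan-2-yl)silyl]oxy}heptan-2-yl]-5,6,7,8-tetrahydronaphthalene-2-carboxylate | COC(=O)c1cc2c(c(OC)c1OC)[C@H](C)CC[C@H]2[C@@H](C)CCC[C@H](C)CO[Si](C(C)C)(C(C)C)C(C)C | intermediate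
21 | methyl (5R,8S)-3,4-dihydroxy-8-[(2S,6S)-7-hydroxy-6-methylheptan-2-yl]-5-methyl-5,6,7,8-tetrahydronaphthalene-2-carboxylate | COC(=O)c1cc2c(c(O)c1O)[C@H](C)CC[C@H]2[C@@H](C)CCC[C@H](C)CO | target

**Count and risks**

Total steps: 15. Longest linear sequence: 12 steps (1 → 21 through steps 1–5 and 9–15); the side-chain branch (steps 6–8) joins at step 9.

Step 9. What may go wrong: slow ionisation of the hindered carbinol, erosion of facial control at the allyl terminus by the ortho C1 arm (a matched/mismatched effect giving the C4 epimer), or epimerisation of the α-branched aldehyde before reduction. The fallback replaces the intermolecular coupling by an Ireland–Claisen rearrangement with 1,3-chirality transfer; it sets out from 5 and 12 and comes back to the route at 17.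
- Aryllithium 6, made from 5 as in step 5, is quenched with DMF to give 2-[(2R)-but-3-en-2-yl]-3,4-dimethoxybenzaldehyde F1.
- Wittig reaction with Ph3P=CHC(O)CH3 in toluene at 80 °C gives (3E)-4-{2-[(2R)-but-3-en-2-yl]-3,4-dimethoxyphenyl}but-3-en-2-one F2.
- CBS reduction with the (S)-methyl oxazaborolidine and BH3·SMe2 gives (2R,3E)-4-{2-[(2R)-but-3-en-2-yl]-3,4-dimethoxyphenyl}but-3-en-2-ol F3.
- Pinnick oxidation of 12 (NaClO2, NaH2PO4, 2-methylbut-2-ene) gives (6S)-6-methyl-7-{[tri(propan-2-yl)silyl]oxy}heptanoic acid F4, and DCC/DMAP coupling with F3 gives the allylic ester F5.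
- LiN(i-Pr)2 in THF at −78 °C followed by Me3SiCl gives the (E)-trimethylsilyl ketene acetal F6, with the chain cis to the allylic oxygen.
- On warming, F6 should rearrange through a chair with the carbinol methyl equatorial, so that the (R)-carbinol centre is transferred to (S)-C4 and the ketene acetal geometry gives (S)-C11. After work-up this is (2S,6S)-2-[(1S,2E)-1-{2-[(2R)-but-3-en-2-yl]-3,4-dimethoxyphenyl}but-2-en-1-yl]-6-methyl-7-{[tri(propan-2-yl)silyl]oxy}heptanoic acid F7.
- LiAlH4 gives the primary alcohol F8, TsCl/Et3N the tosylate F9, and LiEt3BH the propenyl diene 2-[(2R)-but-3-en-2-yl]-1-[(2E,4R,5S,9S)-5,9-dimethyl-10-{[tri(propan-2-yl)silyl]oxy}dec-2-en-4-yl]-3,4-dimethoxybenzene F10.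
- Ring-closing metathesis of F10 under the conditions of step 12 releases propene instead of ethylene and gives 17.

Step 3. What may go wrong: leakage to the linear SN2 product or low enantioselectivity, because the ortho-methoxy group can bind magnesium or copper and twists the aryl group. The fallback forms the C1 centre by a different bond construction; it sets out from 1 and comes back at 4. Wittig methylenation of 1 (Ph3PCH3Br, KOt-Bu, THF) gives 1-ethenyl-2,3-dimethoxybenzene F11. Nickel-catalysed asymmetric hydrovinylation ([(η3-C3H5)NiBr]2, a binaphthol-derived chiral phosphoramidite, Na[B(3,5-(CF3)2C6H3)4], ethylene 1 atm, CH2Cl2, −70 °C) then adds H and vinyl across the styrene in the Markovnikov sense, a reaction established for ortho-methoxystyrenes, and gives 4 with the ligand antipode chosen for R.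

Step 15. What may go wrong: conversion of the side-chain oxygen into a bromide through its dibromoborate, or partial loss of the methyl ester, during the one-pot ether cleavage. The fallback stages the deprotection; it sets out from 20 and comes back at 21.
- Bu4NF in THF removes the silyl group to give methyl (5R,8S)-8-[(2S,6S)-7-hydroxy-6-methylheptan-2-yl]-3,4-dimethoxy-5-methyl-5,6,7,8-tetrahydronaphthalene-2-carboxylate F12.
- Ac2O/pyridine gives the acetate methyl (5R,8S)-8-[(2S,6S)-7-acetoxy-6-methylheptan-2-yl]-3,4-dimethoxy-5-methyl-5,6,7,8-tetrahydronaphthalene-2-carboxylate F13, whose side-chain ester resists BBr3.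
- BBr3 at −78 → 0 °C then cleaves only the two aryl methyl ethers to give methyl (5R,8S)-8-[(2S,6S)-7-acetoxy-6-methylheptan-2-yl]-3,4-dihydroxy-5-methyl-5,6,7,8-tetrahydronaphthalene-2-carboxylate F14.
- HCl in MeOH (from AcCl) removes the acetate by transesterification, which is degenerate for the methyl benzoate, and gives 21.

**Further compounds**

F1 | step 9 | 2-[(2R)-but-3-en-2-yl]-3,4-dimethoxybenzaldehyde | COc1ccc(C=O)c([C@H](C)C=C)c1OC
F2 | step 9 | (3E)-4-{2-[(2R)-but-3-en-2-yl]-3,4-dimethoxyphenyl}but-3-en-2-one | COc1ccc(/C=C/C(C)=O)c([C@H](C)C=C)c1OC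
F3 | step 9 | (2R,3E)-4-{2-[(2R)-but-3-en-2-yl]-3,4-dimethoxyphenyl}but-3-en-2-ol | COc1ccc(/C=C/[C@@H](C)O)c([C@H](C)C=C)c1OC
F4 | step 9 | (6S)-6-methyl-7-{[tri(propan-2-yl)silyl]oxy}heptanoic acid | OC(=O)CCCC[C@H](C)CO[Si](C(C)C)(C(C)C)C(C)C
F5 | step 9 | (2R,3E)-4-{2-[(2R)-but-3-en-2-yl]-3,4-dimethoxyphenyl}but-3-en-2-yl (6S)-6-methyl-7-{[tri(propan-2-yl)silyl]oxy}heptanoate | COc1ccc(/C=C/[C@@H](C)OC(=O)CCCC[C@H](C)CO[Si](C(C)C)(C(C)C)C(C)C)c([C@H](C)C=C)c1OC
F6 | step 9 | (E)-trimethylsilyl ketene acetal of F5 (chain cis to the allylic oxygen) | C[Si](C)(C)O/C(O[C@H](C)/C=C/c1ccc(OC)c(OC)c1[C@H](C)C=C)=C/CCC[C@H](C)CO[Si](C(C)C)(C(C)C)C(C)C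
F7 | step 9 | (2S,6S)-2-[(1S,2E)-1-{2-[(2R)-but-3-en-2-yl]-3,4-dimethoxyphenyl}but-2-en-1-yl]-6-methyl-7-{[tri(propan-2-yl)silyl]oxy}heptanoic acid | COc1ccc([C@@H](/C=C/C)[C@@H](C(O)=O)CCC[C@H](C)CO[Si](C(C)C)(C(C)C)C(C)C)c(c1OC)[C@H](C)C=C
F8 | step 9 | (2S,6S)-2-[(1S,2E)-1-{2-[(2R)-but-3-en-2-yl]-3,4-dimethoxyphenyl}but-2-en-1-yl]-6-methyl-7-{[tri(propan-2-yl)silyl]oxy}heptan-1-ol | COc1ccc([C@@H](/C=C/C)[C@@H](CO)CCC[C@H](C)CO[Si](C(C)C)(C(C)C)C(C)C)c(c1OC)[C@H](C)C=C
F9 | step 9 | (2S,6S)-2-[(1S,2E)-1-{2-[(2R)-but-3-en-2-yl]-3,4-dimethoxyphenyl}but-2-en-1-yl]-6-methyl-7-{[tri(propan-2-yl)silyl]oxy}heptyl 4-methylbenzenesulfonate | COc1ccc([C@@H](/C=C/C)[C@@H](COS(=O)(=O)c2ccc(C)cc2)CCC[C@H](C)CO[Si](C(C)C)(C(C)C)C(C)C)c(c1OC)[C@H](C)C=C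
F10 | step 9 | 2-[(2R)-but-3-en-2-yl]-1-[(2E,4R,5S,9S)-5,9-dimethyl-10-{[tri(propan-2-yl)silyl]oxy}dec-2-en-4-yl]-3,4-dimethoxybenzene | COc1ccc([C@@H](/C=C/C)[C@@H](C)CCC[C@H](C)CO[Si](C(C)C)(C(C)C)C(C)C)c(c1OC)[C@H](C)C=C
F11 | step 3 | 1-ethenyl-2,3-dimethoxybenzene | COc1cccc(C=C)c1OC
F12 | step 15 | methyl (5R,8S)-8-[(2S,6S)-7-hydroxy-6-methylheptan-2-yl]-3,4-dimethoxy-5-methyl-5,6,7,8-tetrahydronaphthalene-2-carboxylate | COC(=O)c1cc2c(c(OC)c1OC)[C@H](C)CC[C@H]2[C@@H](C)CCC[C@H](C)CO
F13 | step 15 | methyl (5R,8S)-8-[(2S,6S)-7-acetoxy-6-methylheptan-2-yl]-3,4-dimethoxy-5-methyl-5,6,7,8-tetrahydronaphthalene-2-carboxylate | COC(=O)c1cc2c(c(OC)c1OC)[C@H](C)CC[C@H]2[C@@H](C)CCC[C@H](C)COC(C)=O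
F14 | step 15 | methyl (5R,8S)-8-[(2S,6S)-7-acetoxy-6-methylheptan-2-yl]-3,4-dihydroxy-5-methyl-5,6,7,8-tetrahydronaphthalene-2-carboxylate | COC(=O)c1cc2c(c(O)c1O)[C@H](C)CC[C@H]2[C@@H](C)CCC[C@H](C)COC(C)=O
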